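## Analysis of the target

Halimane numbering is used throughout (ring A = C1–C5 with C10, ring B = C5–C10, side chain C11–C16, ester carbon C18).

The target 36 is an ent-halim-1(10)-ene. Ring A carries the trisubstituted C1=C10 alkene and the quaternary C4 with a β methyl ester and an α methyl group. Ring B is saturated and carries the α methyl group on C8 and the quaternary C9 with an α methyl group and the β side chain, which ends in a (Z)-cinnamate at C15.

There are five stereocentres: C4 (S), C5 (S, β-H), C8 (R), C9 (S) and the remote C13 (R). C4/C5 and C8/C9 are two vicinal pairs, each containing a quaternary carbon, and they are separated by the sp2 carbon C10. No ring-fusion stereocentre relays configuration between them, and C13 lies too far from the rings to be set by them.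

The (Z)-cinnamate isomerises to the E form under light, acid, radicals or nucleophilic catalysts. The 1(10)-alkene can slip under acid into the tetrasubstituted 5(10) position, which would erase C5. Once C7 is a ketone, C8 becomes epimerisable.

The difficulty is to set C5 relative to C4 next to a quaternary carbon, and C9 relative to C8, with the alkene exactly at C1=C10.

The strategy rests on one feature: C5–H is allylic to C1=C10, and C7 is a ring-B methylene that can be carried as a ketone. The C5–C6 bond together with the 1(10)-alkene is therefore the retron of a Claisen rearrangement of the allyl vinyl ether C6=C7–O–C1–C10=C5, in which oxygen bridges C1 and C7 in a pyran fused to ring A.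

## Retrosynthetic reasoning

**C15 ester.** The acyl–oxygen bond at C15 is cut and the acyl part is carried as an alkyne: 36 comes from the ynoate 35, and 35 from alcohol 33 and phenylpropiolic acid 34. The Z geometry is then created in the last step by syn addition of hydrogen and is never exposed to other reagents. The forward step must stop at the alkene and leave the hindered 1(10)-alkene alone.

**C7.** A carbonyl is added at C7: 33 comes from silyl ether 32, and 32 from ketone 29 through the tosylhydrazone 30. The ketone is the product function of the Claisen step. Its removal must avoid strong base (C8) and strong acid (alkene migration), which is why the hydrazone is reduced with a borane and not by a Wolff–Kishner protocol.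

**C5–C6 (key disconnection).** In 29 the C5–C6 bond is cut, O is reconnected to C1 and the alkene is returned to C5=C10, which gives the 2-methylidene pyran 28. This is the only ring-B bond whose formation closes ring B, creates C5 and places the alkene at C1=C10 in one event. C5 is then derived from a carbinol centre at C1, which a reagent can set, and not from a facial choice on a hindered alkene next to C4. The forward reaction is a thermal [3,3] shift that has to pass through a boat.

**C6=C7.** The enol ether 28 is traced to lactone 27 by carbonyl methylenation; C6 is the one carbon brought by the titanium reagent. A lactone is far easier to assemble and purify than an acid-labile enol ether. The forward step must distinguish the lactone from the C18 ester.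

**Lactone C–O and C8–C9.** Lactone 27 is opened at the acyl–O1 bond to acid 25. Acid 25 is the hydrogenation product of 24, and 24 is disconnected at C8–C9 by an Ireland–Claisen transform to the propionate 21.

- The quaternary C9 next to C8 is the hardest element before the key step. An acyclic chair [3,3] shift sets both centres from one carbinol (C12), which then disappears into the side chain as the C11=C12 alkene.
- An ester-tethered Heck closure from bromide 9 onto a trisubstituted alkene would make C9–C10 and the lactone at once. The alkene face would then be selected only by the conformation of the closing ring. That route was set aside because its outcome at C9 cannot be argued with confidence.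

**C9–C10.** Propionate 21 comes from dienol 19, which is cut between the two sp2 carbons C9 and C10 into bromide 10 and iodide 17 (Suzuki–Miyaura coupling). This is the convergent point; the alkene geometry needed for the sigmatropic step is carried in 17 and transferred with retention.

**Side chain.** Iodide 17 comes from propargylic alcohol 15 by directed hydroalumination–iodination. Alcohol 15 comes from ynone 14 by catalyst-controlled reduction (C12), and 14 from lactone 11 and propynyllithium 12 through 13. C13 is bought with lactone 11. The C15 oxygen is carried as a TBDPS ether so that the TES ether at C1 can later be removed beside it.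

**Ring A.** Bromide 10 comes from alcohol 9, and 9 from bromoenone 8 by oxazaborolidine reduction (C1). Bromoenone 8 comes from enone ester 6, which is reached from aldehyde 4 through acid 5. Aldehyde 4 is the Diels–Alder adduct of diene 1 and methacrolein 2 (C4). The enal is used in place of a methacrylate ester because catalytic enantiocontrol of this cycloaddition is established for α-substituted enals. The price is two redox-neutral steps to the ester.

## Alternatives that were turned down

**Alternative 1:** Ring A is disconnected at C2–C3 and C4–C5.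

- Forward key step: an exo-selective Diels–Alder reaction of the semicyclic ring-B diene A2 (C2=C1–C10=C5) with methacrolein 2 gives the aldehyde A1; the aldehyde is then oxidised and esterified.
- For: it is the most convergent plan. Two bonds, ring A, C4 and C5 arise in one step, the alkene lands directly at C1=C10, and the regiochemistry (quaternary dienophile carbon to the substituted diene terminus) and the exo preference of α-methyl enals are the normal ones.
- Against: the reacting terminus C5 is trisubstituted and neopentyl to C9. The diene face is differentiated only by the two substituents on C9, a methyl group and a CH2CH2R chain of similar size, so the configuration of C4/C5 relative to C8/C9 is poorly secured. A2 still needs C8 and the quaternary C9 built first, so that problem is not avoided.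
- Comparison: on step count after the ring-B fragment this plan is stronger. The chosen route instead fixes C5 by an intramolecular suprafacial transfer from C1, where no facial choice exists.

**Alternative 2:** Both rings are disconnected at C5–C10 and C8–C9.

- Forward key step: an intramolecular [4+2] cycloaddition of the distal C9=C10 bond of a trisubstituted allene with a tethered (E,E)-diene (C5=C6–C7=C8) gives the diene ester A3; the C6=C7 alkene is then hydrogenated selectively.
- For: it forms two rings, two bonds and three stereocentres (C5, C8, C9) in one step, and the remaining allene double bond becomes the 1(10)-alkene. In bond count it is stronger than the chosen step.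
- Against: C9 would be set by the axial chirality of an enantioenriched trisubstituted allene, which must be made beside an acyclic quaternary C4 and C13. Neither reacting partner is activated, so high temperature is needed and addition to the proximal allene bond, [2+2] pathways and endo/exo mixtures compete. The relation of C4 to the new centres depends on the folding of a flexible tether.
- Comparison: the risk is spread over both the precursor and the key step. The chosen route keeps every stereocentre except C5 in established reactions and concentrates the risk in one step with no regiochemical choice.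

**Alternative 3:** Ring B is disconnected at C8–C17 and C9–C11.

- Forward key step: a copper-catalysed asymmetric conjugate methylation of 2-methylcyclohex-2-en-1-one A5 and alkylation of the resulting enolate with the iodide A6 give the ketone A4 in one pot.
- For: it uses cheap materials and a well-known reaction type with catalytic enantiocontrol. Alkylation anti to the new C8 methyl group gives the required trans relation of C17 and C11. In early-stage reliability it is stronger than the chosen route.
- Against: α-substituted cyclohexenones are sluggish acceptors. Alkylation of the resulting hindered enolate with an unactivated primary iodide to form a quaternary carbon competes with proton transfer and O-alkylation. No ring is closed: ring A, the quaternary C4, C5 and the 1(10)-alkene must still be annulated onto the C10 ketone, which defers the hardest stereochemical problem.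
- Comparison: the chosen strategy closes ring B and sets C5 at the point where this alternative stops.

Key step: step 17

Assumption: the sense of induction of the TADDOL, oxazaborolidine and ruthenium catalysts is assigned from the accepted transition-state models; the mirror-image catalysts are equally available if a sense proves opposite.

## Route

Step 1
Reactants: 1 (E)-1-(dimethylamino)-3-(tert-butyldimethylsilyloxy)buta-1,3-diene; 2 methacrolein
Product: 4 (S)-1-methyl-4-oxocyclohex-2-ene-1-carbaldehyde, via endo cycloadduct 3 (not isolated)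
Conditions: (R,R)-1-naphthyl-TADDOL (20 mol %), toluene, −80 °C; then 1 M HCl, THF, 0 °C
Reagents that add atoms: none
Why: Hydrogen-bond-catalysed Diels–Alder reaction of an aminosiloxydiene with an α-substituted enal; the diol activates the aldehyde and shields one face, which sets the quaternary C4, and acid then hydrolyses the silyl enol ether and eliminates dimethylamine to the enone.

Step 2
Reactants: 4 (S)-1-methyl-4-oxocyclohex-2-ene-1-carbaldehyde
Product: 5 (S)-1-methyl-4-oxocyclohex-2-ene-1-carboxylic acid
Conditions: NaClO2, NaH2PO4, 2-methylbut-2-ene, t-BuOH/H2O, 0 °C to rt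
Reagents that add atoms: sodium chlorite, [Na+].[O-]Cl=O
Why: Pinnick oxidation is selective for the aldehyde; the enone is untouched and the quaternary centre cannot epimerise.

Step 3
Reactants: 5 (S)-1-methyl-4-oxocyclohex-2-ene-1-carboxylic acid
Product: 6 methyl (S)-1-methyl-4-oxocyclohex-2-ene-1-carboxylate
Conditions: MeI, K2CO3, DMF, rt
Reagents that add atoms: iodomethane, CI
Why: SN2 O-alkylation of the carboxylate under weak base, which avoids acid-catalysed conjugate addition to the enone.

Step 4
Reactants: 6 methyl (S)-1-methyl-4-oxocyclohex-2-ene-1-carboxylate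
Product: 8 methyl (S)-3-bromo-1-methyl-4-oxocyclohex-2-ene-1-carboxylate, via dibromide 7 (not isolated)
Conditions: Br2, CH2Cl2, 0 °C; then Et3N, 0 °C to rt
Reagents that add atoms: bromine, BrBr
Why: Bromine addition to the enone alkene followed by E1cB loss of HBr leaves bromine on the α-carbon (C10), the standard access to 2-bromoenones.

Step 5
Reactants: 8 methyl (S)-3-bromo-1-methyl-4-oxocyclohex-2-ene-1-carboxylate
Product: 9 methyl (1S,4S)-3-bromo-4-hydroxy-1-methylcyclohex-2-ene-1-carboxylate
Conditions: (R)-2-methyl-CBS-oxazaborolidine (20 mol %), BH3·SMe2, THF, −20 °C; MeOH quench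
Reagents that add atoms: none
Why: Corey–Bakshi–Shibata reduction; the bromoalkenyl arm acts as the large group, so the catalyst and not the remote C4 centre sets the α (1S in halimane numbering) carbinol, and any minor enantiomer of 8 is turned into a separable diastereomer.

Step 6
Reactants: 9 methyl (1S,4S)-3-bromo-4-hydroxy-1-methylcyclohex-2-ene-1-carboxylate
Product: 10 methyl (1S,4S)-3-bromo-1-methyl-4-(triethylsilyloxy)cyclohex-2-ene-1-carboxylate
Conditions: Et3SiCl, imidazole, CH2Cl2, 0 °C to rt
Reagents that add atoms: chlorotriethylsilane, CC[Si](Cl)(CC)CC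
Why: Silylation of the allylic alcohol; TES is chosen because it can later be cleaved beside a primary TBDPS ether.

Step 7
Reactants: 11 (S)-α-methyl-γ-butyrolactone; 12 1-propynyllithium
Product: 13 (S)-7-hydroxy-5-methylhept-2-yn-4-one
Conditions: THF, −78 °C; aq. NH4Cl
Reagents that add atoms: none
Why: Acyl substitution of a lactone by a lithium acetylide stops at the ketone because the tetrahedral alkoxide persists at −78 °C until the quench; C13 is taken from the chiral pool.

Step 8
Reactants: 13 (S)-7-hydroxy-5-methylhept-2-yn-4-one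
Product: 14 (S)-7-(tert-butyldiphenylsilyloxy)-5-methylhept-2-yn-4-one
Conditions: t-BuPh2SiCl, imidazole, CH2Cl2, 0 °C to rt
Reagents that add atoms: tert-butyl(chloro)diphenylsilane, CC(C)(C)[Si](Cl)(c1ccccc1)c1ccccc1
Why: Silylation of the primary alcohol under conditions too mild to enolise the ynone; the TBDPS ether is meant to last until step 20.

Step 9
Reactants: 14 (S)-7-(tert-butyldiphenylsilyloxy)-5-methylhept-2-yn-4-one
Product: 15 (4S,5S)-7-(tert-butyldiphenylsilyloxy)-5-methylhept-2-yn-4-ol
Conditions: RuCl[(S,S)-TsDPEN](p-cymene) (2 mol %), i-PrOH, rt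
Reagents that add atoms: none
Why: Noyori transfer hydrogenation of an ynone; the catalyst recognises the alkyne as the π-substituent and sets the C12 carbinol (S) under reagent control, independent of C13.

Step 10
Reactants: 15 (4S,5S)-7-(tert-butyldiphenylsilyloxy)-5-methylhept-2-yn-4-ol
Product: 17 (2Z,4S,5S)-7-(tert-butyldiphenylsilyloxy)-2-iodo-5-methylhept-2-en-4-ol, via alkenylalanate 16 (not isolated)
Conditions: NaAlH2(OCH2CH2OMe)2, THF, 0 °C to rt; then I2, −78 to 0 °C
Reagents that add atoms: iodine, II
Why: Alkoxide-directed trans-hydroalumination of a propargylic alcohol places aluminium on the distal carbon cis to the carbinol; iodinolysis with retention gives the (Z)-iodide regio- and stereospecifically.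

Step 11
Reactants: 10 methyl (1S,4S)-3-bromo-1-methyl-4-(triethylsilyloxy)cyclohex-2-ene-1-carboxylate; 17 (2Z,4S,5S)-7-(tert-butyldiphenylsilyloxy)-2-iodo-5-methylhept-2-en-4-ol
Product: 19 methyl (1S,4S)-3-[(2Z,4S,5S)-7-(tert-butyldiphenylsilyloxy)-4-hydroxy-5-methylhept-2-en-2-yl]-1-methyl-4-(triethylsilyloxy)cyclohex-2-ene-1-carboxylate, via pinacol boronate 18 (not isolated)
Conditions: B2pin2, PdCl2(dppf) (5 mol %), KOAc, 1,4-dioxane, 80 °C; then 17, aq. K3PO4, 60 °C
Reagents that add atoms: none
Why: Miyaura borylation of the alkenyl bromide followed in the same flask by Suzuki–Miyaura coupling; both sp2 partners react with retention, so ring A ends up cis to C12 across C9=C11 as the next step requires.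

Step 12
Reactants: 19 dienol from step 11; 20 propionic anhydride
Product: 21 12-O-propionate of 19
Conditions: Et3N, DMAP (cat.), CH2Cl2, 0 °C to rt
Reagents that add atoms: none
Why: DMAP-catalysed acylation of the only free hydroxyl group; it installs C7, C8 and C17.

Step 13
Reactants: 21 12-O-propionate of 19
Product: 24 (2S,3S,4E,6S)-8-(tert-butyldiphenylsilyloxy)-3-[(3S,6S)-3-(methoxycarbonyl)-3-methyl-6-(triethylsilyloxy)cyclohex-1-en-1-yl]-2,3,6-trimethyloct-4-enoic acid, via silyl ketene acetal 22 (not isolated), via silyl ester 23 (not isolated)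
Conditions: LiN(i-Pr)2, THF–DMPU (4:1), −78 °C; Me3SiCl, −78 to 50 °C; then 5% aq. citric acid
Reagents that add atoms: none
Why: Ireland–Claisen rearrangement forming C8–C9; deprotonation in THF–DMPU gives the (Z)-silyl ketene acetal, and the chair with the C12 chain equatorial (the other chair would press it against the cis ring-A substituent) transfers the C12 configuration to the quaternary C9 (S) and sets C8 (S), with the (E)-C11=C12 alkene as the trace of the carbinol.

Step 14
Reactants: 24 unsaturated acid from step 13
Product: 25 (2S,3S,6R)-8-(tert-butyldiphenylsilyloxy)-3-[(3S,6S)-3-(methoxycarbonyl)-3-methyl-6-(triethylsilyloxy)cyclohex-1-en-1-yl]-2,3,6-trimethyloctanoic acid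
Conditions: H2 (1 atm), 5% Pt/C, EtOAc, rt
Reagents that add atoms: none
Why: Heterogeneous hydrogenation of the disubstituted C11=C12 alkene; the ring alkene C5=C10 is trisubstituted and flanked by two quaternary carbons and should remain, and the saturated chain removes a 1,5-diene that could compete in step 17.

Step 15
Reactants: 25 saturated acid from step 14
Product: 27 methyl (3S,4S,6S,8aS)-4-[(3R)-5-(tert-butyldiphenylsilyloxy)-3-methylpentyl]-3,4,6-trimethyl-2-oxo-3,4,6,7,8,8a-hexahydro-2H-chromene-6-carboxylate, via hydroxy acid 26 (not isolated)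
Conditions: HF·pyridine, THF–pyridine, 0 °C; then EDCI·HCl, DMAP, CH2Cl2, rt
Reagents that add atoms: none
Why: Buffered fluoride cleaves the secondary TES ether and spares the primary TBDPS ether; carbodiimide activation of the acid closes the δ-lactone by acyl substitution, so the C1–O bond and its configuration are not touched.

Step 16
Reactants: 27 lactone from step 15
Product: 28 methyl (3S,4S,6S,8aS)-4-[(3R)-5-(tert-butyldiphenylsilyloxy)-3-methylpentyl]-3,4,6-trimethyl-2-methylidene-3,4,6,7,8,8a-hexahydro-2H-chromene-6-carboxylate
Conditions: Cp2TiMe2 (1.5 equiv), toluene–THF, pyridine (trace), 65 °C, dark; filtration through basic alumina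
Reagents that add atoms: dimethyltitanocene, C[Ti](C)(C1C=CC=C1)C1C=CC=C1
Why: Petasis methylenation; Cp2Ti=CH2 formed on warming adds to the lactone carbonyl and cycloreverts to the exocyclic enol ether without basic conditions that could epimerise C8, and the δ-lactone, locked in the more electrophilic (E)-ester geometry, should react ahead of the acyclic α-quaternary C18 ester.

Step 17
Reactants: 28 ring-A-fused 2-methylidene pyran from step 16
Product: 29 methyl 7-oxo-15-(tert-butyldiphenylsilyloxy)-ent-halim-1(10)-en-18-oate
Conditions: o-dichlorobenzene (0.02 M), i-Pr2NEt (5 mol %), degassed, base-washed sealed tube, 200 °C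
Reagents that add atoms: none
Why: Proposed new method: on heating, the allyl vinyl ether C6=C7–O–C1–C10=C5 of 28 should undergo a concerted [3,3] shift in which C5–C6 forms while O–C1 breaks, the alkene moves to C1=C10 and C7 becomes a ketone. The closest known reactions are the Claisen ring reorganisations of 2-methylidene-6-alkenyltetrahydropyrans to cycloalkenones and the boat Cope rearrangement of 1,4-dimethylidenecyclohexanes; a Claisen shift between two alkenes that are both exocyclic to the same pyran has not been shown. Ring B (C5–C6–C7–C8–C9–C10) closes by union of the two exocyclic termini C6 and C5 across the pyran, which opens at O–C1; because C8–C9 tie the central atoms C7 and C10 together, the six reacting atoms can only adopt a boat arrangement resembling bicyclo[2.2.2]octane. The new stereocentre C5 is controlled by the C1 carbinol centre: the shift is suprafacial on the C1–C10–C5 allyl unit, so the α oxygen delivers C6 to the α face and leaves H5 β, while C4, C8, C9 and C13 are not touched. The step needs the concerted path to win over ionisation of the allylic C1–O bond and over acid-catalysed migration of the enol ether alkene into the ring; the non-polar solvent, the amine buffer, base-washed glass and the absence of Lewis acids serve this. No regiochemical alternative exists in the pericyclic manifold because only C6 and C5 can reach each other, and formation of the C7 carbonyl makes the reaction irreversible.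

Step 18
Reactants: 29 methyl 7-oxo-15-(tert-butyldiphenylsilyloxy)-ent-halim-1(10)-en-18-oate
Product: 30 C7 tosylhydrazone of 29
Conditions: TsNHNH2, EtOH, 60 °C
Reagents that add atoms: p-toluenesulfonyl hydrazide, Cc1ccc(cc1)S(=O)(=O)NN
Why: Condensation of the ketone with the sulfonyl hydrazide under neutral conditions, which limits enolisation towards C8.

Step 19
Reactants: 30 C7 tosylhydrazone of 29
Product: 32 methyl 15-(tert-butyldiphenylsilyloxy)-ent-halim-1(10)-en-18-oate, via N-borylhydrazine 31 (not isolated)
Conditions: catecholborane, CHCl3, 0 °C to rt; then NaOAc·3H2O, 60 °C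
Reagents that add atoms: none
Why: Hydride addition of catecholborane to the C=N bond, then acetate-induced loss of sulfinate and of nitrogen from the diazene, gives the methylene group without strong base (C8) or strong acid (alkene migration); the alkene is not conjugated to the hydrazone and stays in place.

Step 20
Reactants: 32 methyl 15-(tert-butyldiphenylsilyloxy)-ent-halim-1(10)-en-18-oate
Product: 33 methyl 15-hydroxy-ent-halim-1(10)-en-18-oate
Conditions: Bu4NF, AcOH, THF, rt
Reagents that add atoms: none
Why: Fluoride-mediated cleavage of the silyl ether, buffered so that the hindered methyl ester and the alkene are not affected.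

Step 21
Reactants: 33 methyl 15-hydroxy-ent-halim-1(10)-en-18-oate; 34 phenylpropiolic acid
Product: 35 methyl 15-(3-phenylprop-2-ynoyloxy)-ent-halim-1(10)-en-18-oate
Conditions: DCC, DMAP (cat.), CH2Cl2, 0 °C to rt
Reagents that add atoms: none
Why: Steglich esterification of the unhindered primary alcohol; the alkyne is a stable precursor of the (Z)-alkene.

Step 22
Reactants: 35 methyl 15-(3-phenylprop-2-ynoyloxy)-ent-halim-1(10)-en-18-oate
Product: 36 methyl 15-[(Z)-cinnamoyloxy]-ent-halim-1(10)-en-18-oate (CNP0185575.2)
Conditions: H2 (1 atm), Pd/CaCO3 poisoned with Pb(OAc)2, quinoline, EtOAc–hexane, rt, dark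
Reagents that add atoms: none
Why: Lindlar semihydrogenation; syn addition of one equivalent of hydrogen on the poisoned palladium surface gives the (Z)-cinnamate, and the hindered trisubstituted 1(10)-alkene is not reduced.

## Compound list

1 | (E)-1-(dimethylamino)-3-(tert-butyldimethylsilyloxy)buta-1,3-diene | CN(C)/C=C/C(=C)O[Si](C)(C)C(C)(C)C | starting material
2 | methacrolein | CC(=C)C=O | starting material
3 | endo cycloadduct, (1S,2R)-2-(dimethylamino)-1-methyl-4-(tert-butyldimethylsilyloxy)cyclohex-3-ene-1-carbaldehyde | O=C[C@@]1(C)CCC(O[Si](C)(C)C(C)(C)C)=C[C@H]1N(C)C | intermediate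
4 | (S)-1-methyl-4-oxocyclohex-2-ene-1-carbaldehyde | O=C[C@@]1(C)CCC(=O)C=C1 | intermediate
5 | (S)-1-methyl-4-oxocyclohex-2-ene-1-carboxylic acid | OC(=O)[C@@]1(C)CCC(=O)C=C1 | intermediate
6 | methyl (S)-1-methyl-4-oxocyclohex-2-ene-1-carboxylate | COC(=O)[C@@]1(C)CCC(=O)C=C1 | intermediate
7 | methyl 2,3-dibromo-1-methyl-4-oxocyclohexane-1-carboxylate (quaternary centre as in 6, mixture at the two CHBr carbons) | COC(=O)[C@@]1(C)CCC(=O)C(Br)C1Br | intermediate
8 | methyl (S)-3-bromo-1-methyl-4-oxocyclohex-2-ene-1-carboxylate | COC(=O)[C@@]1(C)CCC(=O)C(Br)=C1 | intermediate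
9 | methyl (1S,4S)-3-bromo-4-hydroxy-1-methylcyclohex-2-ene-1-carboxylate | COC(=O)[C@@]1(C)CC[C@H](O)C(Br)=C1 | intermediate
10 | methyl (1S,4S)-3-bromo-1-methyl-4-(triethylsilyloxy)cyclohex-2-ene-1-carboxylate | COC(=O)[C@@]1(C)CC[C@H](O[Si](CC)(CC)CC)C(Br)=C1 | intermediate
11 | (S)-α-methyl-γ-butyrolactone, (S)-3-methyloxolan-2-one | O=C1[C@@H](C)CCO1 | starting material
12 | 1-propynyllithium | CC#C[Li] | starting material
13 | (S)-7-hydroxy-5-methylhept-2-yn-4-one | CC#CC(=O)[C@@H](C)CCO | intermediate
14 | (S)-7-(tert-butyldiphenylsilyloxy)-5-methylhept-2-yn-4-one | CC#CC(=O)[C@@H](C)CCO[Si](c1ccccc1)(c1ccccc1)C(C)(C)C | intermediate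
15 | (4S,5S)-7-(tert-butyldiphenylsilyloxy)-5-methylhept-2-yn-4-ol | CC#C[C@@H](O)[C@@H](C)CCO[Si](c1ccccc1)(c1ccccc1)C(C)(C)C | intermediate
16 | cyclic sodium alkenyl(alkoxy)aluminate of 15 (aluminium on C2, cis to the C4 oxygen) | CC1=C[C@H]([C@@H](C)CCO[Si](c2ccccc2)(c2ccccc2)C(C)(C)C)O[Al-]1(OCCOC)OCCOC.[Na+] | intermediate
17 | (2Z,4S,5S)-7-(tert-butyldiphenylsilyloxy)-2-iodo-5-methylhept-2-en-4-ol | C/C(I)=C/[C@@H](O)[C@@H](C)CCO[Si](c1ccccc1)(c1ccccc1)C(C)(C)C | intermediate
18 | methyl (1S,4S)-1-methyl-3-(4,4,5,5-tetramethyl-1,3,2-dioxaborolan-2-yl)-4-(triethylsilyloxy)cyclohex-2-ene-1-carboxylate | COC(=O)[C@@]1(C)CC[C@H](O[Si](CC)(CC)CC)C(B2OC(C)(C)C(C)(C)O2)=C1 | intermediate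
19 | methyl (1S,4S)-3-[(2Z,4S,5S)-7-(tert-butyldiphenylsilyloxy)-4-hydroxy-5-methylhept-2-en-2-yl]-1-methyl-4-(triethylsilyloxy)cyclohex-2-ene-1-carboxylate | COC(=O)[C@@]1(C)CC[C@H](O[Si](CC)(CC)CC)C(=C1)/C(C)=C\[C@@H](O)[C@@H](C)CCO[Si](c2ccccc2)(c2ccccc2)C(C)(C)C | intermediate
20 | propionic anhydride | CCC(=O)OC(=O)CC | starting material
21 | 12-O-propionate of 19 | COC(=O)[C@@]1(C)CC[C@H](O[Si](CC)(CC)CC)C(=C1)/C(C)=C\[C@@H](OC(=O)CC)[C@@H](C)CCO[Si](c2ccccc2)(c2ccccc2)C(C)(C)C | intermediate
22 | (Z)-trimethylsilyl ketene acetal of 21 | COC(=O)[C@@]1(C)CC[C@H](O[Si](CC)(CC)CC)C(=C1)/C(C)=C\[C@@H](O/C(O[Si](C)(C)C)=C/C)[C@@H](C)CCO[Si](c2ccccc2)(c2ccccc2)C(C)(C)C | intermediate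
23 | trimethylsilyl ester of 24 | COC(=O)[C@@]1(C)CC[C@H](O[Si](CC)(CC)CC)C(=C1)[C@@](C)(/C=C/[C@@H](C)CCO[Si](c2ccccc2)(c2ccccc2)C(C)(C)C)[C@H](C)C(=O)O[Si](C)(C)C | intermediate
24 | (2S,3S,4E,6S)-8-(tert-butyldiphenylsilyloxy)-3-[(3S,6S)-3-(methoxycarbonyl)-3-methyl-6-(triethylsilyloxy)cyclohex-1-en-1-yl]-2,3,6-trimethyloct-4-enoic acid | COC(=O)[C@@]1(C)CC[C@H](O[Si](CC)(CC)CC)C(=C1)[C@@](C)(/C=C/[C@@H](C)CCO[Si](c2ccccc2)(c2ccccc2)C(C)(C)C)[C@H](C)C(O)=O | intermediate
25 | (2S,3S,6R)-8-(tert-butyldiphenylsilyloxy)-3-[(3S,6S)-3-(methoxycarbonyl)-3-methyl-6-(triethylsilyloxy)cyclohex-1-en-1-yl]-2,3,6-trimethyloctanoic acid | COC(=O)[C@@]1(C)CC[C@H](O[Si](CC)(CC)CC)C(=C1)[C@@](C)(CC[C@@H](C)CCO[Si](c2ccccc2)(c2ccccc2)C(C)(C)C)[C@H](C)C(O)=O | intermediate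
26 | hydroxy acid, 25 without the triethylsilyl group | COC(=O)[C@@]1(C)CC[C@H](O)C(=C1)[C@@](C)(CC[C@@H](C)CCO[Si](c2ccccc2)(c2ccccc2)C(C)(C)C)[C@H](C)C(O)=O | intermediate
27 | methyl (3S,4S,6S,8aS)-4-[(3R)-5-(tert-butyldiphenylsilyloxy)-3-methylpentyl]-3,4,6-trimethyl-2-oxo-3,4,6,7,8,8a-hexahydro-2H-chromene-6-carboxylate | COC(=O)[C@@]1(C)CC[C@@H]2OC(=O)[C@@H](C)[C@](C)(CC[C@@H](C)CCO[Si](c3ccccc3)(c3ccccc3)C(C)(C)C)C2=C1 | intermediate
28 | methyl (3S,4S,6S,8aS)-4-[(3R)-5-(tert-butyldiphenylsilyloxy)-3-methylpentyl]-3,4,6-trimethyl-2-methylidene-3,4,6,7,8,8a-hexahydro-2H-chromene-6-carboxylate | COC(=O)[C@@]1(C)CC[C@@H]2OC(=C)[C@@H](C)[C@](C)(CC[C@@H](C)CCO[Si](c3ccccc3)(c3ccccc3)C(C)(C)C)C2=C1 | intermediate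
29 | methyl 7-oxo-15-(tert-butyldiphenylsilyloxy)-ent-halim-1(10)-en-18-oate | COC(=O)[C@@]1(C)CCC=C2[C@@H]1CC(=O)[C@@H](C)[C@]2(C)CC[C@@H](C)CCO[Si](c3ccccc3)(c3ccccc3)C(C)(C)C | intermediate
30 | C7 tosylhydrazone of 29 | COC(=O)[C@@]1(C)CCC=C2[C@@H]1CC(=NNS(=O)(=O)c3ccc(C)cc3)[C@@H](C)[C@]2(C)CC[C@@H](C)CCO[Si](c4ccccc4)(c4ccccc4)C(C)(C)C | intermediate
31 | N-(1,3,2-benzodioxaborol-2-yl) tosylhydrazine from 30 (C7 configuration undefined) | COC(=O)[C@@]1(C)CCC=C2[C@@H]1CC(N(B3Oc4ccccc4O3)NS(=O)(=O)c3ccc(C)cc3)[C@@H](C)[C@]2(C)CC[C@@H](C)CCO[Si](c3ccccc3)(c3ccccc3)C(C)(C)C | intermediate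
32 | methyl 15-(tert-butyldiphenylsilyloxy)-ent-halim-1(10)-en-18-oate | COC(=O)[C@@]1(C)CCC=C2[C@@H]1CC[C@@H](C)[C@]2(C)CC[C@@H](C)CCO[Si](c3ccccc3)(c3ccccc3)C(C)(C)C | intermediate
33 | methyl 15-hydroxy-ent-halim-1(10)-en-18-oate | COC(=O)[C@@]1(C)CCC=C2[C@@H]1CC[C@@H](C)[C@]2(C)CC[C@@H](C)CCO | intermediate
34 | phenylpropiolic acid | OC(=O)C#Cc1ccccc1 | starting material
35 | methyl 15-(3-phenylprop-2-ynoyloxy)-ent-halim-1(10)-en-18-oate | COC(=O)[C@@]1(C)CCC=C2[C@@H]1CC[C@@H](C)[C@]2(C)CC[C@@H](C)CCOC(=O)C#Cc1ccccc1 | intermediate
36 | methyl 15-[(Z)-cinnamoyloxy]-ent-halim-1(10)-en-18-oate (CNP0185575.2) | COC(=O)[C@@]1(C)CCC=C2[C@@H]1CC[C@@H](C)[C@]2(C)CC[C@@H](C)CCOC(=O)/C=C\c1ccccc1 | target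

## Step count and least certain steps

Total: 22 steps. Longest linear sequence: 18 steps (steps 1–6, then 11–22). The side-chain branch (steps 7–10) joins at step 11.

**Step 17 (key step).** The boat transition state may lie too high, so that ionisation of the allylic C1–O bond takes over. That would bring stepwise recombination at C1, elimination to a diene and loss of the chirality transfer. Traces of acid may also move the exocyclic enol ether alkene into the ring before the shift occurs.

Fallback by known chemistry, setting out from acid 25 and returning at ketone 29. The C7 acid of 25 is methylated (Me3SiCHN2) to the diester F1. The TES ether is cleaved with HF·pyridine to the allylic alcohol F2, which is acetylated at once (Ac2O, DMAP) to the acetate F3. Ireland–Claisen rearrangement of F3 (LiN(i-Pr)2, Me3SiCl, −78 to 60 °C, kinetic deprotonation of the acetate methyl group) moves a two-carbon unit from the C1 oxygen to C5 with the same suprafacial chirality transfer and gives the C5 acetic acid F4 with the C1=C10 alkene. Methylation gives the triester F5. Dieckmann condensation (KN(SiMe3)2, THF) between C6 and the C7 ester closes ring B as the β-keto ester F6, and Krapcho demethoxycarbonylation (LiCl, wet DMSO, 140 °C) gives 29.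

**Step 16.** The titanium methylidene may not distinguish cleanly between the lactone carbonyl and the C18 methyl ester, which would lead to double methylenation. The enol ether may also isomerise into the ring on acidic surfaces.

Fallback, setting out from acid 25 and returning at 28. BH3·SMe2 reduces only the free acid to the primary alcohol F7. Oxidation with the periodinane DMP gives the aldehyde F8. Ohira–Bestmann homologation (dimethyl 1-diazo-2-oxopropylphosphonate, K2CO3, MeOH, 0 °C) gives the alkyne F9. HF·pyridine frees the alkynol F10, and 6-exo-dig hydroalkoxylation with a monovalent gold catalyst (Ph3PAuCl/AgOTf, amine-buffered work-up) gives 28 with no carbonyl discrimination needed.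

**Step 13.** Incomplete control of the ketene acetal geometry would erode the configuration at C8. Bond formation at the congested quaternary C9 may also be slow enough for the silyl ketene acetal to decompose.

Fallback, setting out from dienol 19 and returning at lactone 27. Acetylation (Ac2O, DMAP) gives the acetate F11, whose Ireland–Claisen rearrangement has no enolate geometry and sets only C9, giving the acid F12. Hydrogenation (H2, Pt/C) gives the saturated acid F13, and HF·pyridine then EDCI closes the lactone F14. Methylation of its lithium enolate (LiN(i-Pr)2, MeI, −78 °C) anti to the larger C9 substituent then installs C17 and gives 27.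

**Step 19.** Hydride transfer to the hindered hydrazone may stall, and prolonged heating during hydrazone formation or decomposition may epimerise C8.

Fallback, setting out from ketone 29 and returning at 32. NaBH4 in MeOH gives the C7 alcohol F15. NaH, CS2 and MeI give the xanthate F16, and Barton–McCombie reduction (Bu3SnH, AIBN, toluene, 110 °C) gives 32.

## Further compounds

F1 | step 17 | C7 methyl ester of 25 | COC(=O)[C@@]1(C)CC[C@H](O[Si](CC)(CC)CC)C(=C1)[C@@](C)(CC[C@@H](C)CCO[Si](c2ccccc2)(c2ccccc2)C(C)(C)C)[C@H](C)C(=O)OC
F2 | step 17 | C1 allylic alcohol, F1 without the triethylsilyl group | COC(=O)[C@@]1(C)CC[C@H](O)C(=C1)[C@@](C)(CC[C@@H](C)CCO[Si](c2ccccc2)(c2ccccc2)C(C)(C)C)[C@H](C)C(=O)OC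
F3 | step 17 | C1 acetate of F2 | COC(=O)[C@@]1(C)CC[C@H](OC(C)=O)C(=C1)[C@@](C)(CC[C@@H](C)CCO[Si](c2ccccc2)(c2ccccc2)C(C)(C)C)[C@H](C)C(=O)OC
F4 | step 17 | C5 acetic acid with the C1=C10 alkene (ring B open between C6 and C7) | COC(=O)[C@@]1(C)CCC=C([C@@H]1CC(O)=O)[C@@](C)(CC[C@@H](C)CCO[Si](c2ccccc2)(c2ccccc2)C(C)(C)C)[C@H](C)C(=O)OC
F5 | step 17 | methyl ester of F4 | COC(=O)[C@@]1(C)CCC=C([C@@H]1CC(=O)OC)[C@@](C)(CC[C@@H](C)CCO[Si](c2ccccc2)(c2ccccc2)C(C)(C)C)[C@H](C)C(=O)OC
F6 | step 17 | 6-methoxycarbonyl derivative of 29 (C6 configuration undefined) | COC(=O)[C@@]1(C)CCC=C2[C@@H]1C(C(=O)OC)C(=O)[C@@H](C)[C@]2(C)CC[C@@H](C)CCO[Si](c3ccccc3)(c3ccccc3)C(C)(C)C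
F7 | step 16 | C7 primary alcohol from 25 | COC(=O)[C@@]1(C)CC[C@H](O[Si](CC)(CC)CC)C(=C1)[C@@](C)(CC[C@@H](C)CCO[Si](c2ccccc2)(c2ccccc2)C(C)(C)C)[C@H](C)CO
F8 | step 16 | C7 aldehyde | COC(=O)[C@@]1(C)CC[C@H](O[Si](CC)(CC)CC)C(=C1)[C@@](C)(CC[C@@H](C)CCO[Si](c2ccccc2)(c2ccccc2)C(C)(C)C)[C@H](C)C=O
F9 | step 16 | terminal alkyne (C6≡C7) with the C1 triethylsilyl ether | COC(=O)[C@@]1(C)CC[C@H](O[Si](CC)(CC)CC)C(=C1)[C@@](C)(CC[C@@H](C)CCO[Si](c2ccccc2)(c2ccccc2)C(C)(C)C)[C@H](C)C#C
F10 | step 16 | alkynol, F9 without the triethylsilyl group | COC(=O)[C@@]1(C)CC[C@H](O)C(=C1)[C@@](C)(CC[C@@H](C)CCO[Si](c2ccccc2)(c2ccccc2)C(C)(C)C)[C@H](C)C#C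
F11 | step 13 | 12-O-acetate of 19 | COC(=O)[C@@]1(C)CC[C@H](O[Si](CC)(CC)CC)C(=C1)/C(C)=C\[C@@H](OC(C)=O)[C@@H](C)CCO[Si](c2ccccc2)(c2ccccc2)C(C)(C)C
F12 | step 13 | 17-nor analogue of 24 | COC(=O)[C@@]1(C)CC[C@H](O[Si](CC)(CC)CC)C(=C1)[C@@](C)(/C=C/[C@@H](C)CCO[Si](c2ccccc2)(c2ccccc2)C(C)(C)C)CC(O)=O
F13 | step 13 | 17-nor analogue of 25 | COC(=O)[C@@]1(C)CC[C@H](O[Si](CC)(CC)CC)C(=C1)[C@@](C)(CC[C@@H](C)CCO[Si](c2ccccc2)(c2ccccc2)C(C)(C)C)CC(O)=O
F14 | step 13 | 17-nor analogue of lactone 27 | COC(=O)[C@@]1(C)CC[C@@H]2OC(=O)C[C@](C)(CC[C@@H](C)CCO[Si](c3ccccc3)(c3ccccc3)C(C)(C)C)C2=C1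
F15 | step 19 | methyl 7-hydroxy-15-(tert-butyldiphenylsilyloxy)-ent-halim-1(10)-en-18-oate (C7 configuration undefined) | COC(=O)[C@@]1(C)CCC=C2[C@@H]1CC(O)[C@@H](C)[C@]2(C)CC[C@@H](C)CCO[Si](c3ccccc3)(c3ccccc3)C(C)(C)C
F16 | step 19 | S-methyl xanthate of F15 | COC(=O)[C@@]1(C)CCC=C2[C@@H]1CC(OC(=S)SC)[C@@H](C)[C@]2(C)CC[C@@H](C)CCO[Si](c3ccccc3)(c3ccccc3)C(C)(C)C
A1 | alternative 1 | 15-(tert-butyldimethylsilyloxy)-ent-halim-1(10)-en-18-al | O=C[C@@]1(C)CCC=C2[C@@H]1CC[C@@H](C)[C@]2(C)CC[C@@H](C)CCO[Si](C)(C)C(C)(C)C
A2 | alternative 1 | tert-butyl{[(3R)-5-[(1S,6R)-2-ethenyl-1,6-dimethylcyclohex-2-en-1-yl]-3-methylpentyl]oxy}dimethylsilane | C=CC1=CCC[C@@H](C)[C@]1(C)CC[C@@H](C)CCO[Si](C)(C)C(C)(C)C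
A3 | alternative 2 | methyl 15-(tert-butyldimethylsilyloxy)-ent-halima-1(10),6-dien-18-oate | COC(=O)[C@@]1(C)CCC=C2[C@@H]1C=C[C@@H](C)[C@]2(C)CC[C@@H](C)CCO[Si](C)(C)C(C)(C)C
A4 | alternative 3 | (2S,3R)-2-[(3R)-5-(tert-butyldimethylsilyloxy)-3-methylpentyl]-2,3-dimethylcyclohexan-1-one | O=C1CCC[C@@H](C)[C@]1(C)CC[C@@H](C)CCO[Si](C)(C)C(C)(C)C
A5 | alternative 3 | 2-methylcyclohex-2-en-1-one | CC1=CCCCC1=O
A6 | alternative 3 | (S)-tert-butyl[(5-iodo-3-methylpentyl)oxy]dimethylsilane | ICC[C@@H](C)CCO[Si](C)(C)C(C)(C)C
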